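After 30 min you stop two flasks, dawn and midnight, and ask which holds the longer chains.

| setting | elm | oak | dawn | midnight |
|---|---|---|---|---|
| free monomer | 0.20 M | 0.20 M | 0.20 M | 0.20 M |
| initiator | 1.4 mM | 6.9 mM | 4.6 mM | 1.2 mM |
| remark | run made earlier | run made earlier |  |  |
| time |  |  | 30 min | 30 min |

- elm (time / min: monomer in chains / %, free monomer / %): 5.00: 12.1, 88.1; 10.0: 24.5, 75.5; 15.0: 32.5, 67.0; 20.0: 39.2, 61.2; 25.0: 43.2, 56.5; 30.0: 45.9, 53.7
- oak (time / min: monomer in chains / %, free monomer / %): 2.00: 15.7, 84.7; 6.00: 47.1, 53.4; 10.0: 59.4, 39.9; 15.0: 65.3, 33.1; 25.0: 68.9, 29.0; 30.0: 69.3, 28.5

(standard deviation of a reading: 0.3 percentage points)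

- which of the two ends with the longer chains by the average number of monomer units in a chain (chains begun, living or dead) ("neither" if they lie within 10 %) (dawn / midnight / neither)
- average number of monomer units in a chain (chains begun, living or dead) at the end, dawn
- average number of monomer units in a chain (chains begun, living or dead) at the end, midnight

- the average divides the monomer in chains by the number of chains begun, living and dead together
- the numbers in the tables scatter with a standard deviation of 0.3 percentage points
- the earlier runs do not show the number of chains; that part of a forecast is a guess

Write the balance of initiator, the reagent charged in the smaller amount: in dawn, 4.6 mM is less than the 0.20 M of free monomer. Suppose each chain begun costs one initiator, and call f the share of initiator that begins a chain. The length is then x/f times the charge ratio, [free monomer]₀/[initiator]₀, where x is the part of the free monomer in chains. That ratio is 43.5 for dawn and 167 for midnight.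

From elm to oak, initiator rises 4.93-fold but x, read at 30.0 min, rises 1.51-fold, which reads as a power of 0.258. My own reckoning with that power gives x of 62.4 % for dawn and 44.1 % for midnight. With f at its ceiling of one, the lengths are 27.1 and 73.5, and any smaller f lengthens them.

Turn the question round: for dawn to come level, its f would have to be 0.369 of midnight's. The runs do not show f, so this is a guess, but I expect no such gap and commit to midnight.

The forecast also says midnight, with 31 for dawn and 78 for midnight, on the assumption that “initiation is quick and nearly complete”, with f about 0.9.

    free monomer + initiator → living end + monomer in chains (k = 0.0442 M⁻¹ s⁻¹)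
    free monomer + living end → monomer in chains + living end, rate k2*[living end]*[free monomer] (k = 0.731 M⁻¹ s⁻¹)
    monomer in chains + living end → free monomer + living end, rate k3*[living end] as long as [monomer in chains] is above zero (k = 0.0382 s⁻¹)
    living end + monomer in chains → dead end A (k = 0.00948 M⁻¹ s⁻¹)
    initiator → spent initiator B (k = 0.00240 s⁻¹)

The flask gives midnight, with 91.1 units against 37.4 for dawn. In dawn at 7.48 min, the half-life of initiator by its step with free monomer is 2.3 min, shorter than the 4.8 min of the step to spent initiator B alone. Yet at 30.0 min dawn has 0 % of its initiator left and 1.06 mM of the 4.6 mM stands as spent initiator B, so f is 76.9 %, and the charge ratio with x of 66.1 % gives 37.4. In a further flask, the same as dawn but with 0.018 M of initiator, the same reckoning gives 10.5, and the average length there is 10.5.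

Readings and results were generated by integration on assumed constants.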